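The partition ratio 15 of step 1 favours the second phase, so this flask feeds its reaction phase by a slow leak of reagent.

    reagent in the reaction phase ⇌ reagent in the second phase, rate k1*([reagent in the reaction phase] - [reagent in the second phase]/K1) per volume of the first phase (K1 = 15, k1 = 0.0541 min⁻¹)
    substrate + reagent in the reaction phase ⇌ target (K2 = 9.46 L mol⁻¹, k2 = 22.4 L mol⁻¹ min⁻¹)
    target ⇌ product in the second phase, rate k3*([target] - [product in the second phase]/K3) per volume of the first phase (K3 = 2.70, k3 = 0.0522 min⁻¹)
    target → decomposed product (k4 = 0.0123 min⁻¹)
    reagent in the reaction phase + target → over-reaction product (k5 = 0.0196 L mol⁻¹ min⁻¹)

substrate 0.16 M; reagent in the second phase 0.144 M; time 2.5 h; volume of the second phase over the first 1.0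

- amounts and yields of target count product in the second phase too
- in the second phase: reagent in the second phase, product in the second phase; everything else is in the first
- charges count per volume of the first phase; a concentration in a rate is the amount of a species over the volume of its own phase; every rate counts per litre of the first phase
- run time (flask): 2.5 h

- target and product in the second phase together at 2.5 h, in percent of the substrate charged
- the change that raises the amount of target and product in the second phase together at 2.5 h, in percent of the substrate charged most ("none" if none brings more than 2 percentage points) (cedar / oak / elm / none)
- amount of target and product in the second phase together at 2.5 h, in percent of the substrate charged, after elm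

We write R for reagent in the reaction phase, T for target still in the first phase and P for product in the second phase. We hold substrate and reagent in the second phase at their charges and reckon only the correction, the material that passes. In this flask the leak starts at F = k1·cBq/K1 = 5.19 × 10⁻⁴ M min⁻¹. Forward binding alone, at the charged substrate, gives reagent in the reaction phase a half-life of 0.19 min, much shorter than the 12.8 min of transfer, so we take T as g = K2·cA = 1.51 times R, a pseudo-first-order binding. Setting the leak k1(cBq/K1 − R) equal to the loss of T with P still empty, (k3 + k4)T, gives our estimate of the standing level of target, T* = gF/(k1 + g(k3 + k4)), which is 0.005181 M. P fills towards K3·T* with time K3/k3 = 51.7 min, so by 2.5 h it has reached a share 0.945 of that, and target and P together stand at 3.55 times T*.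

That gives us 11.5 % for this flask, and 17.0 % after elm, which doubles k1 in both F and the denominator. Cedar doubles F and so T*, while we let oak shorten the filling alone, so our choice is cedar.

The forecast, stepped by hand, gives 13 %, cedar and 15.2 %, on the ground that “Doubling the reagent should nearly double the flux, so cedar wins.”

The simulation gives 12.9 % and 15.1 %, and cedar wins with 11 percentage points, against 2.2 points for elm and 0.85 points for oak. At 2.50 h this flask holds T at 0.006113 M, beside our T*, with P at 2.38 times T. In the neighbouring flask, with 0.64 M of substrate, the same reckoning puts T* at 0.007072 M and target and P together at 3.92 % of that substrate charge. The run of that neighbouring flask gives 5.37 %, of which 3.73 % is in the second phase.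

(The numbers of this flask come from no measurement; the rest is arithmetic.)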